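The synthesis rests on disconnecting the bond between the carbonyl carbon of one 2,4-dihydroxybenzoyl group and ring carbon C3 of the tetrahydrofuran (O1, C2–C5), the aroyl that is cis to the C2 aryl. The key step adds an aroyl radical to C3 of the C2=C3 enol ether of a (4R,5R)-trans-4-aroyl-2,5-diaryl-4,5-dihydrofuran; C–C bond formation anti to the C4 aroyl and hydrogen transfer to the O1- and aryl-stabilised C2 radical anti to the new substituent set C3 and C2 (2,3-cis, 3,4-trans, 2,5-cis) in one operation. Its precursor comes from an enantioenriched chalcone-derived aldol by phenacylation and cyclodehydration.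

Key step: step 7

Remarks on the chemistry
- Ring atoms are numbered O1, C2, C3, C4, C5 as in the target, C3 being the carbon that receives the aroyl group in the key step; Bn = benzyl, TES = triethylsilyl.
- Assumption: compounds 1, 2, 7 and 11 are taken as commercial.
- Assumption: the ferrocenyl diphosphine enantiomer named in step 2 is taken to deliver the (R)-configured C–B bond; if the sense of induction is the opposite, its mirror image is used.

Step 1
Reactants: 1 1-[2,4-bis(benzyloxy)phenyl]ethan-1-one; 2 4-(benzyloxy)benzaldehyde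
Product: 3 (E)-1-[2,4-bis(benzyloxy)phenyl]-3-[4-(benzyloxy)phenyl]prop-2-en-1-one
Conditions: KOH (50% aq.), EtOH–THF, rt
Reagents that add atoms: none
Why: Claisen–Schmidt condensation of a methyl ketone with a non-enolisable aldehyde; dehydration of the aldol should give the more stable E-enone.

Step 2
Reactants: 3 (E)-1-[2,4-bis(benzyloxy)phenyl]-3-[4-(benzyloxy)phenyl]prop-2-en-1-one
Product: 5 (R)-1-[2,4-bis(benzyloxy)phenyl]-3-[4-(benzyloxy)phenyl]-3-hydroxypropan-1-one, via boryl ketone 4 (not isolated)
Conditions: CuCl (3 mol%), NaOtBu (6 mol%), (S)-1-[(R)-2-(diphenylphosphino)ferrocenyl]ethyldicyclohexylphosphine (3 mol%), B2pin2, MeOH (2 equiv), THF, rt; then NaBO3·4H2O, THF–H2O, rt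
Reagents that add atoms: sodium perborate tetrahydrate, [Na+].[O-]OB=O.O.O.O.O
Why: Copper-catalysed asymmetric conjugate borylation, in which the ligand-bound Cu–Bpin species adds to one enantioface of the enone (catalyst control sets the future C5), followed by C–B oxidation with retention.

Step 3
Reactants: 5 (R)-1-[2,4-bis(benzyloxy)phenyl]-3-[4-(benzyloxy)phenyl]-3-hydroxypropan-1-one
Product: 6 (R)-1-[2,4-bis(benzyloxy)phenyl]-3-[4-(benzyloxy)phenyl]-3-[(triethylsilyl)oxy]propan-1-one
Conditions: TESCl, imidazole, DMF, 0 °C to rt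
Reagents that add atoms: chlorotriethylsilane, CC[Si](Cl)(CC)CC
Why: Silyl ether formation at the secondary alcohol masks the aldol hydroxyl so that the ketone can later be enolised without retro-aldol cleavage; no stereocentre is touched.

Step 4
Reactants: 6 (R)-1-[2,4-bis(benzyloxy)phenyl]-3-[4-(benzyloxy)phenyl]-3-[(triethylsilyl)oxy]propan-1-one; 7 2-bromo-1-[4-(benzyloxy)phenyl]ethan-1-one
Product: 8 1-[4-(benzyloxy)phenyl]-4-[2,4-bis(benzyloxy)phenyl]-3-{(R)-[4-(benzyloxy)phenyl][(triethylsilyl)oxy]methyl}butane-1,4-dione (both epimers at the carbon that becomes C4)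
Conditions: LiN(SiMe3)2 (1.1 equiv), THF, −78 °C; then 7, THF–DMPU, −78 to −40 °C
Reagents that add atoms: none
Why: Enolate alkylation: the ketone has one enolisable position and the lithium enolate should be alkylated by the reactive α-bromoketone at low temperature; the new centre (future C4) forms as a mixture that step 5 equilibrates.

Step 5
Reactants: 8 1-[4-(benzyloxy)phenyl]-4-[2,4-bis(benzyloxy)phenyl]-3-{(R)-[4-(benzyloxy)phenyl][(triethylsilyl)oxy]methyl}butane-1,4-dione
Product: 10 [(2R,3R)-2,5-bis[4-(benzyloxy)phenyl]-2,3-dihydrofuran-3-yl][2,4-bis(benzyloxy)phenyl]methanone (in target numbering: C2=C3 enol ether with the aroyl at C4 trans to the aryl at C5), via cyclic methyl ketal 9 (not isolated)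
Conditions: PPTS (0.2 equiv), MeOH–CH2Cl2, rt; then toluene, PPTS, 4 Å MS, 80 °C; then DBU (0.2 equiv), rt
Reagents that add atoms: none
Why: Cyclodehydration of a γ-hydroxy ketone: mild acid removes the TES group, the C5 hydroxyl closes onto the 4-benzyloxyphenyl ketone (the only five-membered option) as the methyl ketal, warming expels methanol to the aryl-conjugated enol ether, and DBU equilibrates the ketone α-carbon C4 through its dienolate to the more stable 4,5-trans isomer while C5 stays fixed.

Step 6
Reactants: 11 2,4-bis(benzyloxy)benzoic acid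
Product: 12 Se-phenyl 2,4-bis(benzyloxy)benzenecarboselenoate
Conditions: PhSeSePh (1.2 equiv), Bu3P (1.3 equiv), CH2Cl2, rt
Reagents that add atoms: diphenyl diselenide, c1ccc(cc1)[Se][Se]c1ccccc1
Why: Phosphine-mediated redox condensation: the selenophosphonium salt activates the carboxylate as an acyloxyphosphonium ion, which benzeneselenolate attacks to give the acyl selenide.

Step 7
Reactants: 10 [(2R,3R)-2,5-bis[4-(benzyloxy)phenyl]-2,3-dihydrofuran-3-yl][2,4-bis(benzyloxy)phenyl]methanone; 12 Se-phenyl 2,4-bis(benzyloxy)benzenecarboselenoate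
Product: 13 [(2S,3R,4R,5R)-2,5-bis[4-(benzyloxy)phenyl]tetrahydrofuran-3,4-diyl]bis{[2,4-bis(benzyloxy)phenyl]methanone}
Conditions: 12 (2 equiv), Bu3SnH (2.2 equiv, syringe pump, 8 h), Et3B (0.3 equiv)/air, toluene (0.3 M in 10), 20 °C; aq. KF work-up
Reagents that add atoms: none
Why: Et3B/air starts a stannane chain in which Bu3Sn• abstracts the phenylseleno group of 12; the aroyl radical adds to C3, the unsubstituted end of the C2=C3 enol ether, because this gives the C2 radical stabilised by O1 and the C2 aryl ring, and Bu3SnH then transfers hydrogen to C2. The closest known reaction type is the intermolecular addition of acyl radicals from acyl selenides to styrene-type alkenes under tin hydride chain conditions. No ring is closed. C3 is set by attack on the ring face anti to the neighbouring C4 aroyl group (3,4-trans), and C2 by hydrogen delivery anti to the new C3 aroyl group and to the C5 aryl group, which leaves the C2 aryl cis to both (2,3-cis, 2,5-cis), the less stable arrangement under kinetic control. The step needs addition to outrun direct reduction of the aroyl radical, which slow addition of the stannane and a high concentration of 10 should secure. It also needs a neutral medium at room temperature so that the enolisable C3 and C4 centres and the C2 radical (ring-opening β-scission) survive.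

Step 8
Reactants: 13 [(2S,3R,4R,5R)-2,5-bis[4-(benzyloxy)phenyl]tetrahydrofuran-3,4-diyl]bis{[2,4-bis(benzyloxy)phenyl]methanone}
Product: 14 [(2S,3R,4R,5R)-2,5-bis(4-hydroxyphenyl)tetrahydrofuran-3,4-diyl]bis[(2,4-dihydroxyphenyl)methanone] (CNP0237262.2)
Conditions: H2 (1 atm), 10% Pd/C, EtOAc–MeOH, rt
Reagents that add atoms: none
Why: Catalytic hydrogenolysis should cleave the six aryl benzyl ethers faster than the hindered cyclic benzylic C–O bonds, and under neutral conditions, so C3 and C4 (α to the ketones) are not epimerised.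

Compound list
1 | 1-[2,4-bis(benzyloxy)phenyl]ethan-1-one | CC(=O)c1ccc(OCc2ccccc2)cc1OCc1ccccc1 | starting material
2 | 4-(benzyloxy)benzaldehyde | O=Cc1ccc(OCc2ccccc2)cc1 | starting material
3 | (E)-1-[2,4-bis(benzyloxy)phenyl]-3-[4-(benzyloxy)phenyl]prop-2-en-1-one | O=C(/C=C/c1ccc(OCc2ccccc2)cc1)c1ccc(OCc2ccccc2)cc1OCc1ccccc1 | intermediate
4 | (R)-1-[2,4-bis(benzyloxy)phenyl]-3-[4-(benzyloxy)phenyl]-3-(4,4,5,5-tetramethyl-1,3,2-dioxaborolan-2-yl)propan-1-one | O=C(C[C@H](c1ccc(OCc2ccccc2)cc1)B1OC(C)(C)C(C)(C)O1)c1ccc(OCc2ccccc2)cc1OCc1ccccc1 | intermediate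
5 | (R)-1-[2,4-bis(benzyloxy)phenyl]-3-[4-(benzyloxy)phenyl]-3-hydroxypropan-1-one | O=C(C[C@H](c1ccc(OCc2ccccc2)cc1)O)c1ccc(OCc2ccccc2)cc1OCc1ccccc1 | intermediate
6 | (R)-1-[2,4-bis(benzyloxy)phenyl]-3-[4-(benzyloxy)phenyl]-3-[(triethylsilyl)oxy]propan-1-one | O=C(C[C@H](c1ccc(OCc2ccccc2)cc1)O[Si](CC)(CC)CC)c1ccc(OCc2ccccc2)cc1OCc1ccccc1 | intermediate
7 | 2-bromo-1-[4-(benzyloxy)phenyl]ethan-1-one | O=C(CBr)c1ccc(OCc2ccccc2)cc1 | starting material
8 | 1-[4-(benzyloxy)phenyl]-4-[2,4-bis(benzyloxy)phenyl]-3-{(R)-[4-(benzyloxy)phenyl][(triethylsilyl)oxy]methyl}butane-1,4-dione (epimers at C3 of the butanedione) | O=C(CC(C(=O)c1ccc(OCc2ccccc2)cc1OCc1ccccc1)[C@H](c1ccc(OCc2ccccc2)cc1)O[Si](CC)(CC)CC)c1ccc(OCc2ccccc2)cc1 | intermediate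
9 | [2,4-bis(benzyloxy)phenyl]{(2R)-2,5-bis[4-(benzyloxy)phenyl]-5-methoxytetrahydrofuran-3-yl}methanone (mixture at the ketal carbon and at the aroyl-bearing carbon) | COC1(c2ccc(OCc3ccccc3)cc2)CC(C(=O)c2ccc(OCc3ccccc3)cc2OCc2ccccc2)[C@H](c2ccc(OCc3ccccc3)cc2)O1 | intermediate
10 | [(2R,3R)-2,5-bis[4-(benzyloxy)phenyl]-2,3-dihydrofuran-3-yl][2,4-bis(benzyloxy)phenyl]methanone | O=C(c1ccc(OCc2ccccc2)cc1OCc1ccccc1)[C@@H]1C=C(c2ccc(OCc3ccccc3)cc2)O[C@H]1c1ccc(OCc2ccccc2)cc1 | intermediate
11 | 2,4-bis(benzyloxy)benzoic acid | O=C(O)c1ccc(OCc2ccccc2)cc1OCc1ccccc1 | starting material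
12 | Se-phenyl 2,4-bis(benzyloxy)benzenecarboselenoate | O=C([Se]c1ccccc1)c1ccc(OCc2ccccc2)cc1OCc1ccccc1 | intermediate
13 | [(2S,3R,4R,5R)-2,5-bis[4-(benzyloxy)phenyl]tetrahydrofuran-3,4-diyl]bis{[2,4-bis(benzyloxy)phenyl]methanone} | O=C(c1ccc(OCc2ccccc2)cc1OCc1ccccc1)[C@@H]1[C@@H](C(=O)c2ccc(OCc3ccccc3)cc2OCc2ccccc2)[C@H](c2ccc(OCc3ccccc3)cc2)O[C@@H]1c1ccc(OCc2ccccc2)cc1 | intermediate
14 | [(2S,3R,4R,5R)-2,5-bis(4-hydroxyphenyl)tetrahydrofuran-3,4-diyl]bis[(2,4-dihydroxyphenyl)methanone] | O=C(c1ccc(O)cc1O)[C@@H]1[C@@H](C(=O)c2ccc(O)cc2O)[C@H](c2ccc(O)cc2)O[C@@H]1c1ccc(O)cc1 | target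

Total step count: 8. Longest linear sequence: 7 steps (steps 1, 2, 3, 4, 5, 7, 8); step 6 is a one-step branch.

Steps most likely to fail

Step 7. The aroyl radical may be reduced by the stannane, or may take a hydrogen atom from its own ortho benzyloxy methylene (1,5-shift), before it adds to the electron-rich enol ether; the C2 radical may also open the ring by β-scission. Each of these lowers conversion more than selectivity. The fallback sets out from 10 and the acid 11 (step 6 is then not needed) and comes back at 13. It generates the same aroyl radical catalytically and without a hydride chain carrier: the excited photocatalyst [Ir{dF(CF3)ppy}2(dtbbpy)]PF6 oxidises PPh3, the carboxylate of 11 captures the phosphine radical cation, and β-scission of the phosphoranyl radical releases the aroyl radical. After addition to C3, the C2 radical is quenched by catalytic 2,4,6-triisopropylbenzenethiol, which the reduced photocatalyst and 2,6-lutidinium turn over (MeCN, blue LEDs, rt). The stereochemical argument is unchanged and no new compound is made (F0).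

Step 4. The lithium enolate of the β-silyloxy ketone may expel triethylsilanolate (back to chalcone 3) or be quenched by proton transfer from the acidic α-bromoketone, so that C-alkylation stalls. The fallback sets out from 6 and comes back at 8 by a conjugate-addition route. Direct α-methylenation of 6 (paraformaldehyde, diisopropylammonium trifluoroacetate, THF, 60 °C) should give the enone (S)-1-[2,4-bis(benzyloxy)phenyl]-2-{[4-(benzyloxy)phenyl][(triethylsilyl)oxy]methyl}prop-2-en-1-one F1. A thiazolium-catalysed Stetter reaction with aldehyde 2 (3-benzyl-5-(2-hydroxyethyl)-4-methylthiazolium chloride, Et3N, dioxane, 70 °C) then adds the acyl anion equivalent of 2 to the terminal methylene carbon and should give 8 without any enolate alkylation.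

Step 8. Selenium or tin residues may poison the palladium surface, and prolonged exposure may hydrogenolyse the two benzylic ring C–O bonds (C2–O1, C5–O1) or reduce the aryl ketones once the benzyl ethers are gone. The fallback sets out from 13 and comes back at 14 by Lewis-acid dealkylation instead of hydrogenolysis: BCl3 (excess) with pentamethylbenzene as benzyl-cation scavenger, CH2Cl2, −78 °C, methanol quench. It needs neither a metal surface nor hydrogen, and no new compound is made (F0).

Further compounds
F0 | step 7 | none | none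
F1 | step 4 | (S)-1-[2,4-bis(benzyloxy)phenyl]-2-{[4-(benzyloxy)phenyl][(triethylsilyl)oxy]methyl}prop-2-en-1-one | C=C(C(=O)c1ccc(OCc2ccccc2)cc1OCc1ccccc1)[C@H](c1ccc(OCc2ccccc2)cc1)O[Si](CC)(CC)CC
F0 | step 8 | none | none
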